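To the colleague who wanted a quick number for the flask and guessed that the percentages of cedar would carry over, I replied that the two earlier runs argued against it.

| setting | cedar | elm | flask |
|---|---|---|---|
| solid substrate | 0.14 M | 0.22 M | 0.10 M |
| gas | 7.8 mM (held) | 7.8 mM (held) | 7.8 mM (held) |
| remark | run made earlier | run made earlier |  |
| time |  |  | 8.0 h |

| run | time / h | target / % | solid substrate / % |
|---|---|---|---|
| cedar | 0.417 | 0 | 79.5 |
| cedar | 1.33 | 3.2 | 70.6 |
| cedar | 2.00 | 4.4 | 67.2 |
| cedar | 3.00 | 6.6 | 60.6 |
| cedar | 5.00 | 12.8 | 46.7 |
| elm | 0.417 | 0.9 | 86.2 |
| elm | 1.33 | 1.6 | 81.5 |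
| elm | 2.00 | 4.4 | 78.2 |
| elm | 3.00 | 3.7 | 73.7 |
| elm | 5.00 | 9.1 | 68.1 |

(each reading ± 1 percentage point)
- percentages count the solid substrate that a species holds: one side product counts as two
- solid, in amounts per volume of the solution: solid substrate
- at the start none of reagent is dissolved
- steps under discussion: solid substrate <-> dissolved substrate; dissolved substrate + reagent -> target; 2 dissolved substrate -> side product; gas <-> reagent
- at the start none of the solid substrate is in solution
- noon: doubling the saturation concentration of gas, all else as stated
- spring: doubling the transfer coefficient of the gas, all else as stated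
- midnight: doubling the dissolution coefficient of the solid substrate, all else as stated
- dusk: doubling the solubility of the solid substrate, all else as stated
1. target at 8.0 h, in percent of the solid substrate charged
2. the change that raises the amount of target at 8.0 h, in percent of the solid substrate charged most ("none" if none brings more than 2 percentage points) (noon / spring / midnight / dusk / none)
3. amount of target at 8.0 h, in percent of the solid substrate charged, after dusk

By 5.00 h cedar held 12.8% of target and elm 9.1%, so the percentages differed, but as c(target) per hour cedar made 3.58 mM h⁻¹ and elm 4.00 mM h⁻¹, a gap smaller than the 0.440 mM h⁻¹ that one reading's scatter of 1 percentage point is worth in elm. I therefore carried their mean, 3.79 mM h⁻¹, as the charge-blind rate, the c(target) made per hour as read from cedar and elm within that scatter, a pseudo-zero-order rate as read while solid stood and with gas held at 7.8 mM, and for a flask under those same conditions the percentage then followed as that rate times the time, divided by the charge. After a first drop of 29.5 mM, the runs lost 9.35 mM h⁻¹ of solid, so I expected the flask's solid to last until about 7.95 h, close to the asked 8.0 h, and I committed to 30.4%.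

The forecast gave 29%, from 25% to 33%, slightly below my figure; it chose noon, holding that “the target rate is proportional to gas saturation”, and put dusk at 31%, from 25% to 37%.

The flask gave 30.7%, with noon adding 25 points and dusk giving 28.6%.

    solid substrate ⇌ dissolved substrate, rate k1*(cs1 - [dissolved substrate]) while solid is left; crystals form when [dissolved substrate] > cs1 (solubility = 34.0 mM, k = 0.0720 min⁻¹)
    dissolved substrate + reagent → target (k = 0.730 M⁻¹ min⁻¹)
    2 dissolved substrate → side product (k = 0.0430 M⁻¹ min⁻¹)
    gas ⇌ reagent, rate k4*(csat - [reagent]) (kL = 0.0140 min⁻¹)

At 4.00 h the flask's dissolved substrate stood at 93.7% of saturation and its reagent at 37.6% of saturation. Its result over 8.0 h comes to 3.84 mM h⁻¹ against the charge-blind rate of 3.79 mM h⁻¹, and that rate put to the same flask stopped at 5.0 h gave 19.0%, where the flask held 18.5% of target.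

The earlier runs and the new flask stem from a simulated flask with made-up constants; the scatter is artificial.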